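**Plan**

- Cuts, in retrosynthetic order: the upper interflavan bond C4(top)–C8(middle); then ring C of the middle unit across O1–C2 and C3–C4; then the bond from the middle C4 carbon to ring A of the middle unit, which leads back to a C6 aldehyde on the bottom catechin.
- Enabling feature: C4 of the middle unit is a doubly benzylic CH between ring A of its own unit and C6 of ring A of the bottom unit. Ring A carries O1 ortho to it, so O1, C8a, C4a and C4 form an o-quinone methide, and C2–C3 (aryl on C2, oxygen on C3) is the enol ester of an arylacetaldehyde.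
- Forward, bottom unit and partner: (+)-catechin is benzylated, brominated at C8 (blocking group) and formylated at C6. A magnesium phenoxide adds through its ortho carbon to give the o-hydroxybenzhydrol. The (E)-enol acetate is made in three steps from 3,4-bis(benzyloxy)benzaldehyde.
- Forward, assembly: the acid-catalysed [4+2] closes ring C of the middle unit onto the bottom unit. The top unit (the same bromocatechin, oxidised at C4) is then attached to C8 of the new ring A with a silyl triflate. Deacetylation and one hydrogenolysis finish the synthesis.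
- Stereochemistry: C2 and C3 of the top and bottom units come from (+)-catechin. C2, C3 and C4 of the middle unit arise in the cycloaddition (E-alkene gives 2,3-trans, aryl-endo approach gives 3,4-trans, chiral phosphate gives the absolute sense). C4 of the top unit is set by attack anti to its 3-benzyloxy group.

Key step: step 9

Remark: the sense of induction of the phosphoric acid in step 9 cannot be derived from a close analogue. The enantiomer of the acid is chosen to deliver the (2R,3S) middle unit; since the chiral bottom unit makes the alternative product a separable diastereomer, the first run would show which enantiomer is needed.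
Remark: 3,4-bis(benzyloxy)benzaldehyde 10 is taken as a purchased compound (it is the dibenzyl ether of protocatechualdehyde).

**Route**

Step 1
Reactants: 1 (+)-catechin
Product: 2 5,7,3',4'-tetra-O-benzyl-(+)-catechin (3-OH free, 2R,3S)
Conditions: BnBr (4.4 equiv), K2CO3, DMF, 0 °C → rt
Reagents that add atoms: benzyl bromide, BrCc1ccccc1
Why: Williamson etherification with a carbonate base ionises only the four phenols, so the secondary 3-OH and the C2/C3 stereocentres stay untouched.

Step 2
Reactants: 2 5,7,3',4'-tetra-O-benzyl-(+)-catechin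
Product: 3 3,5,7,3',4'-penta-O-benzyl-(+)-catechin
Conditions: NaH, BnBr, n-Bu4NI (cat.), DMF, 0 °C → rt
Reagents that add atoms: benzyl bromide, BrCc1ccccc1
Why: Williamson etherification of the secondary alkoxide caps the last hydroxyl so that no acidic proton interferes with the organometallic and acid-mediated steps that follow.

Step 3
Reactants: 3 3,5,7,3',4'-penta-O-benzyl-(+)-catechin
Product: 4 8-bromo-3,5,7,3',4'-penta-O-benzyl-(+)-catechin
Conditions: NBS (1.0 equiv), CH2Cl2, −78 °C → −20 °C
Reagents that add atoms: N-bromosuccinimide, O=C1CCC(=O)N1Br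
Why: Electrophilic aromatic bromination of the trialkoxy ring A should take place at C8, its most nucleophilic position, and the bromide then blocks C8 against every later electrophile.

Step 4
Reactants: 4 8-bromo-3,5,7,3',4'-penta-O-benzyl-(+)-catechin
Product: 6 8-bromo-6-formyl-3,5,7,3',4'-penta-O-benzyl-(+)-catechin, via C6 N,N-dimethyliminium chloride 5 (not isolated)
Conditions: POCl3, DMF, 0 → 60 °C; then aq. NaOAc, rt
Reagents that add atoms: N,N-dimethylformamide, CN(C)C=O; water, O
Why: Vilsmeier–Haack formylation: with C8 blocked, the chloroiminium ion can only attack C6 of ring A (the dialkoxy ring B is far less reactive), and hydrolysis of iminium 5 should give the aldehyde.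

Step 5
Reactants: 6 8-bromo-6-formyl-3,5,7,3',4'-penta-O-benzyl-(+)-catechin; 7 3,5-bis(benzyloxy)phenol
Product: 9 (8-bromo-3,5,7,3',4'-penta-O-benzylcatechin-6-yl)[2-hydroxy-4,6-bis(benzyloxy)phenyl]methanol (both carbinol epimers), via bromomagnesium 3,5-bis(benzyloxy)phenoxide 8 (not isolated)
Conditions: 7, EtMgBr (1.0 equiv), Et2O, 0 °C; solvent switch to toluene; 6, rt; pH 7 phosphate buffer
Reagents that add atoms: none
Why: Ortho-selective hydroxyalkylation of a magnesium phenoxide: in the non-donor solvent the aldehyde binds to magnesium and is delivered to the ortho carbon through a six-membered chelate; the two ortho positions of 7 are equivalent, and the carbinol epimer mixture is harmless because step 9 erases that centre.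

Step 6
Reactants: 10 3,4-bis(benzyloxy)benzaldehyde
Product: 11 (E)-2-[3,4-bis(benzyloxy)styryl]-4,4,5,5-tetramethyl-1,3,2-dioxaborolane
Conditions: CH2(Bpin)2, lithium 2,2,6,6-tetramethylpiperidide, THF, 0 °C; then 10, −78 °C → rt
Reagents that add atoms: bis[(pinacolato)boryl]methane, C(B1OC(C)(C)C(C)(C)O1)B1OC(C)(C)C(C)(C)O1
Why: Boron–Wittig olefination: the lithiated geminal bis(boronate) adds to the aldehyde and syn-eliminates a boron–oxygen fragment, which should give the trans-alkenylboronate.

Step 7
Reactants: 11 (E)-2-[3,4-bis(benzyloxy)styryl]-4,4,5,5-tetramethyl-1,3,2-dioxaborolane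
Product: 12 potassium (E)-[3,4-bis(benzyloxy)styryl]trifluoroborate
Conditions: KHF2 (aq.), MeOH, rt
Reagents that add atoms: potassium hydrogen difluoride, [K+].F.[F-]
Why: Standard conversion of a pinacol boronate into its trifluoroborate salt, which leaves the alkene geometry untouched and provides the boron form used in the next coupling.

Step 8
Reactants: 12 potassium (E)-[3,4-bis(benzyloxy)styryl]trifluoroborate
Product: 13 (E)-2-[3,4-bis(benzyloxy)phenyl]vinyl acetate
Conditions: AcOH, CuBr (10 mol%), DMAP (20 mol%), 4 Å MS, O2 (1 atm), CH2Cl2, 40 °C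
Reagents that add atoms: acetic acid, CC(=O)O
Why: Copper-catalysed oxidative C–O coupling of an alkenyltrifluoroborate with a carboxylic acid (Chan–Lam type) transfers the alkenyl group to the acetate oxygen with retention of the (E) geometry.

Step 9
Reactants: 9 (8-bromo-3,5,7,3',4'-penta-O-benzylcatechin-6-yl)[2-hydroxy-4,6-bis(benzyloxy)phenyl]methanol; 13 (E)-2-[3,4-bis(benzyloxy)phenyl]vinyl acetate
Product: 15 3-O-acetyl-5,7,3',4'-tetra-O-benzylcatechin-(4α→6)-8-bromo-3,5,7,3',4'-penta-O-benzylcatechin (middle unit 2R,3S, 2,3-trans-3,4-trans), via o-quinone methide 14 (not isolated)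
Conditions: 3,3'-bis(2,4,6-triisopropylphenyl)-1,1'-binaphthyl-2,2'-diyl hydrogen phosphate (10 mol%, the one enantiomer that gives 15), 13 (3 equiv), 5 Å MS, CH2Cl2, −20 °C → rt, slow addition of 9
Reagents that add atoms: none
Why: Proposed new method: the chiral acid ionises the doubly benzylic carbinol of 9 (either epimer) and keeps the resulting o-quinone methide 14 as a hydrogen-bonded ion pair with its phosphate; the acetoxy-bearing carbon of 13 then bonds to the methide carbon (C3–C4) and the phenolic oxygen closes on the benzylic alkene carbon (O1–C2), an asynchronous inverse-electron-demand [4+2] with C–C bond formation leading, which closes the pyran ring C of the middle unit in the [4+2] mode. The closest known reactions are chiral-phosphoric-acid-catalysed [4+2] cycloadditions of o-quinone methides, generated from o-hydroxybenzyl alcohols, with styrenes, enamides and enol ethers; a β-acyloxystyrene reacting with styrene-type regiochemistry has not been shown, hence the label. The required regioselectivity (oxygen at C3, aryl at C2) should follow from the 4-benzyloxy group of ring B, which stabilises positive charge at the aryl-bearing carbon far better than the acylated enol oxygen can at the other carbon. C2 and C3 become trans because the (E) geometry of 13 is carried into the ring, and C3 and C4 become trans because the alkene approaches with its aryl group endo to a methide whose bottom-unit aryl points away from the carbonyl oxygen; this all-equatorial 2,3-trans-3,4-trans chroman is also the most stable isomer, so a stepwise closure would lead to it as well. The absolute sense at C2, C3 and C4 (2R,3S, 4α) is imposed by the chiral phosphate, the remote stereocentres of the bottom unit serving only to make the wrong-sense product a separable diastereomer. Only one quinone methide can arise because the phenol ring of 9 carries a single hydroxyl ortho to the carbinol, the C8 bromide and the benzyl ethers do not respond to the weak acid, and slow addition of 9 to excess 13 should suppress Friedel–Crafts self-condensation.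

Step 10
Reactants: 4 8-bromo-3,5,7,3',4'-penta-O-benzyl-(+)-catechin
Product: 16 8-bromo-4β-(2-ethoxyethoxy)-3,5,7,3',4'-penta-O-benzylcatechin
Conditions: DDQ (2 equiv), 2-ethoxyethanol, CH2Cl2, rt
Reagents that add atoms: 2-ethoxyethanol, CCOCCO
Why: Benzylic oxidation: DDQ abstracts hydride from C4–H, activated by ring A, and the alcohol traps the cation trans to the C2 aryl group; the C4 configuration is of no consequence because step 11 ionises this centre again.

Step 11
Reactants: 15 3-O-acetyl-5,7,3',4'-tetra-O-benzylcatechin-(4α→6)-8-bromo-3,5,7,3',4'-penta-O-benzylcatechin; 16 8-bromo-4β-(2-ethoxyethoxy)-3,5,7,3',4'-penta-O-benzylcatechin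
Product: 18 8-bromo-3,5,7,3',4'-penta-O-benzylcatechin-(4α→8)-3-O-acetyl-5,7,3',4'-tetra-O-benzylcatechin-(4α→6)-8-bromo-3,5,7,3',4'-penta-O-benzylcatechin, via flavan-4-yl cation 17 (not isolated)
Conditions: Me3SiOSO2CF3 (0.3 equiv), 16 (1.2 equiv), CH2Cl2, −78 °C; Et3N quench
Reagents that add atoms: none
Why: Lewis-acid-promoted Friedel–Crafts flavan coupling: the silyl triflate ionises the C4 ether of 16 to cation 17, which C8 of the middle unit of 15 (the more nucleophilic and less shielded of its two free ring A positions) should attack anti to the 3-benzyloxy group to give the 3,4-trans (4α) bond, while the C8 bromide of 16 prevents self-condensation of the donor.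

Step 12
Reactants: 18 protected trimer acetate
Product: 19 8-bromo-3,5,7,3',4'-penta-O-benzylcatechin-(4α→8)-5,7,3',4'-tetra-O-benzylcatechin-(4α→6)-8-bromo-3,5,7,3',4'-penta-O-benzylcatechin (middle 3-OH free)
Conditions: NaOMe (cat.), MeOH/THF, rt → 40 °C
Reagents that add atoms: none
Why: Methoxide-catalysed transesterification (Zemplén-type deacylation) removes the only ester; benzyl ethers, aryl bromides and the interflavan bonds are inert to methoxide.

Step 13
Reactants: 19 tetradeca-O-benzyl dibromo trimer
Product: 20 catechin-(4α→8)-catechin-(4α→6)-catechin (CNP0178679.4)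
Conditions: H2 (1 atm), Pd(OH)2 on carbon, Et3N (2.2 equiv), THF/MeOH/H2O, rt
Reagents that add atoms: none
Why: Catalytic hydrogenolysis should cleave the fourteen benzyl ethers and reduce both aryl bromides in one operation, with Et3N taking up the HBr so that the acid-labile interflavan bonds never meet free acid and no stereocentre is touched.

**Compound list**

1 | (+)-catechin, (2R,3S) | O[C@H]1Cc2c(O)cc(O)cc2O[C@@H]1c1ccc(O)c(O)c1 | starting material
2 | 5,7,3',4'-tetra-O-benzyl-(+)-catechin | O[C@H]1Cc2c(OCc3ccccc3)cc(OCc3ccccc3)cc2O[C@@H]1c1ccc(OCc2ccccc2)c(OCc2ccccc2)c1 | intermediate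
3 | 3,5,7,3',4'-penta-O-benzyl-(+)-catechin | c1c(OCc3ccccc3)cc2c(c1OCc3ccccc3)C[C@H](OCc3ccccc3)[C@@H](c1ccc(OCc3ccccc3)c(OCc3ccccc3)c1)O2 | intermediate
4 | 8-bromo-3,5,7,3',4'-penta-O-benzyl-(+)-catechin | c1c(OCc3ccccc3)c(Br)c2c(c1OCc3ccccc3)C[C@H](OCc3ccccc3)[C@@H](c1ccc(OCc3ccccc3)c(OCc3ccccc3)c1)O2 | intermediate
5 | C6 N,N-dimethyliminium chloride of 4 (not isolated) | C[N+](C)=Cc1c(OCc3ccccc3)c(Br)c2c(c1OCc3ccccc3)C[C@H](OCc3ccccc3)[C@@H](c1ccc(OCc3ccccc3)c(OCc3ccccc3)c1)O2.[Cl-] | intermediate
6 | 8-bromo-6-formyl-3,5,7,3',4'-penta-O-benzyl-(+)-catechin | O=Cc1c(OCc3ccccc3)c(Br)c2c(c1OCc3ccccc3)C[C@H](OCc3ccccc3)[C@@H](c1ccc(OCc3ccccc3)c(OCc3ccccc3)c1)O2 | intermediate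
7 | 3,5-bis(benzyloxy)phenol | Oc1cc(OCc2ccccc2)cc(OCc2ccccc2)c1 | starting material
8 | bromomagnesium 3,5-bis(benzyloxy)phenoxide (not isolated) | Br[Mg]Oc1cc(OCc2ccccc2)cc(OCc2ccccc2)c1 | intermediate
9 | (8-bromo-3,5,7,3',4'-penta-O-benzylcatechin-6-yl)[2-hydroxy-4,6-bis(benzyloxy)phenyl]methanol, mixture of carbinol epimers | OC(c1c(O)cc(OCc3ccccc3)cc1OCc3ccccc3)c1c(OCc3ccccc3)c(Br)c2c(c1OCc3ccccc3)C[C@H](OCc3ccccc3)[C@@H](c1ccc(OCc3ccccc3)c(OCc3ccccc3)c1)O2 | intermediate
10 | 3,4-bis(benzyloxy)benzaldehyde | O=Cc1ccc(OCc2ccccc2)c(OCc2ccccc2)c1 | starting material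
11 | (E)-2-[3,4-bis(benzyloxy)styryl]-4,4,5,5-tetramethyl-1,3,2-dioxaborolane | CC1(C)OB(/C=C/c2ccc(OCc3ccccc3)c(OCc3ccccc3)c2)OC1(C)C | intermediate
12 | potassium (E)-[3,4-bis(benzyloxy)styryl]trifluoroborate | [K+].F[B-](F)(F)/C=C/c1ccc(OCc2ccccc2)c(OCc2ccccc2)c1 | intermediate
13 | (E)-2-[3,4-bis(benzyloxy)phenyl]vinyl acetate | CC(=O)O/C=C/c1ccc(OCc2ccccc2)c(OCc2ccccc2)c1 | intermediate
14 | o-quinone methide from 9: 3,5-bis(benzyloxy)-6-[(E)-(8-bromo-penta-O-benzylcatechin-6-yl)methylidene]cyclohexa-2,4-dien-1-one, drawn with the aryl group anti to the carbonyl (not isolated) | O=C1C=C(OCc3ccccc3)C=C(OCc3ccccc3)/C1=C\c1c(OCc3ccccc3)c(Br)c2c(c1OCc3ccccc3)C[C@H](OCc3ccccc3)[C@@H](c1ccc(OCc3ccccc3)c(OCc3ccccc3)c1)O2 | intermediate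
15 | 3-O-acetyl-5,7,3',4'-tetra-O-benzylcatechin-(4α→6)-8-bromo-3,5,7,3',4'-penta-O-benzylcatechin | c1ccccc1COc1cc(OCc3ccccc3)c2c(c1)O[C@H](c1ccc(OCc3ccccc3)c(OCc3ccccc3)c1)[C@@H](OC(C)=O)[C@@H]2c1c(OCc3ccccc3)c(Br)c2c(c1OCc3ccccc3)C[C@H](OCc3ccccc3)[C@@H](c1ccc(OCc3ccccc3)c(OCc3ccccc3)c1)O2 | intermediate
16 | 8-bromo-4β-(2-ethoxyethoxy)-3,5,7,3',4'-penta-O-benzylcatechin (catechin configuration at C2 and C3; drawn as the 4β, 2,4-trans epimer) | c1ccccc1COc1cc(OCc3ccccc3)c2c(c1Br)O[C@H](c1ccc(OCc3ccccc3)c(OCc3ccccc3)c1)[C@@H](OCc1ccccc1)[C@H]2OCCOCC | intermediate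
17 | 8-bromo-3,5,7,3',4'-penta-O-benzylflavan-4-yl cation, triflate (not isolated) | c1ccccc1COc1cc(OCc3ccccc3)c2c(c1Br)O[C@H](c1ccc(OCc3ccccc3)c(OCc3ccccc3)c1)[C@@H](OCc1ccccc1)[CH+]2.[O-]S(=O)(=O)C(F)(F)F | intermediate
18 | 8-bromo-penta-O-benzylcatechin-(4α→8)-3-O-acetyl-tetra-O-benzylcatechin-(4α→6)-8-bromo-penta-O-benzylcatechin | c1ccccc1COc1cc(OCc3ccccc3)c2c(c1Br)O[C@H](c1ccc(OCc3ccccc3)c(OCc3ccccc3)c1)[C@@H](OCc1ccccc1)[C@@H]2c1c(OCc3ccccc3)cc(OCc3ccccc3)c2c1O[C@H](c1ccc(OCc3ccccc3)c(OCc3ccccc3)c1)[C@@H](OC(C)=O)[C@@H]2c1c(OCc3ccccc3)c(Br)c2c(c1OCc3ccccc3)C[C@H](OCc3ccccc3)[C@@H](c1ccc(OCc3ccccc3)c(OCc3ccccc3)c1)O2 | intermediate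
19 | 8-bromo-penta-O-benzylcatechin-(4α→8)-tetra-O-benzylcatechin-(4α→6)-8-bromo-penta-O-benzylcatechin (middle 3-OH free) | c1ccccc1COc1cc(OCc3ccccc3)c2c(c1Br)O[C@H](c1ccc(OCc3ccccc3)c(OCc3ccccc3)c1)[C@@H](OCc1ccccc1)[C@@H]2c1c(OCc3ccccc3)cc(OCc3ccccc3)c2c1O[C@H](c1ccc(OCc3ccccc3)c(OCc3ccccc3)c1)[C@@H](O)[C@@H]2c1c(OCc3ccccc3)c(Br)c2c(c1OCc3ccccc3)C[C@H](OCc3ccccc3)[C@@H](c1ccc(OCc3ccccc3)c(OCc3ccccc3)c1)O2 | intermediate
20 | catechin-(4α→8)-catechin-(4α→6)-catechin, all units (2R,3S), both interflavan bonds 3,4-trans | Oc1cc(O)c2c(c1)O[C@H](c1ccc(O)c(O)c1)[C@@H](O)[C@@H]2c1c(O)cc(O)c2c1O[C@H](c1ccc(O)c(O)c1)[C@@H](O)[C@@H]2c1c(O)cc2c(c1O)C[C@H](O)[C@@H](c1ccc(O)c(O)c1)O2 | target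

**Step count and risks**

Total steps: 13. Longest linear sequence: 9 steps (steps 1, 2, 3, 4, 5, 9, 11, 12, 13).

Steps most likely to fail:

1. Step 9. The weakly nucleophilic enol acetate may add too slowly to the crowded, strongly stabilised quinone methide, so that Friedel–Crafts self-condensation through the free positions of the phloroglucinol rings takes over. Addition with enol-type regiochemistry or poor facial selectivity under the phosphate are further possibilities. The fallback uses known chemistry, sets out from 2 and 4 and returns at 15. Alcohol 2 is acetylated (Ac2O, pyridine, DMAP) to 3-O-acetyl-5,7,3',4'-tetra-O-benzyl-(+)-catechin F1. DDQ and 2-ethoxyethanol then oxidise F1 at C4 to 3-O-acetyl-4β-(2-ethoxyethoxy)-5,7,3',4'-tetra-O-benzylcatechin F2. Me3SiOSO2CF3-promoted Friedel–Crafts condensation of F2 with an excess of bromide 4 in CH2Cl2 at −78 °C should give 15 directly: C8 of 4 is blocked so only C6 can attack, and attack occurs anti to the participating 3-acetoxy group (4α).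

2. Step 5. The di-ortho-alkoxy aldehyde may add sluggishly to the hindered ortho carbon. The magnesium alkoxide formed may also ionise and take up a second phenoxide (triarylmethane formation), or the carbinol may be lost by dehydration on silica. The fallback sets out from 7 (with 6) and returns at 9. Ortho-selective bromination of 7 (NBS, cat. i-Pr2NH, CH2Cl2, 0 °C) gives 2-bromo-3,5-bis(benzyloxy)phenol F3. Two equivalents of n-BuLi (THF, −78 °C) deprotonate it and exchange bromine for lithium to give lithium 2-lithio-3,5-bis(benzyloxy)phenoxide F4. F4 adds as a preformed aryl nucleophile to aldehyde 6 at −78 °C, and work-up at pH 7 should give 9.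

3. Step 11. The cation may attack C6 instead of C8 of the middle unit, the product may be alkylated a second time, or the acid may scramble the 4→6 bond already present. The fallback sets out from 16 and returns at 18. Exchange of the 2-ethoxyethoxy group for an arylthio group (2,6-dimethylbenzenethiol, BF3·OEt2, CH2Cl2, −78 °C) gives 8-bromo-4β-(2,6-dimethylphenylthio)-3,5,7,3',4'-penta-O-benzylcatechin F5. This donor is switched on by a soft thiophilic activator, N-iodosuccinimide (CH2Cl2, −78 → −30 °C), in the absence of any Lewis or Brønsted acid, and under these conditions should couple with 15 to give 18.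

**Further compounds**

F1 | step 9 | 3-O-acetyl-5,7,3',4'-tetra-O-benzyl-(+)-catechin | CC(=O)O[C@H]1Cc2c(OCc3ccccc3)cc(OCc3ccccc3)cc2O[C@@H]1c1ccc(OCc2ccccc2)c(OCc2ccccc2)c1
F2 | step 9 | 3-O-acetyl-4β-(2-ethoxyethoxy)-5,7,3',4'-tetra-O-benzylcatechin | c1ccccc1COc1cc(OCc3ccccc3)c2c(c1)O[C@H](c1ccc(OCc3ccccc3)c(OCc3ccccc3)c1)[C@@H](OC(C)=O)[C@H]2OCCOCC
F3 | step 5 | 2-bromo-3,5-bis(benzyloxy)phenol | Oc1cc(OCc2ccccc2)cc(OCc2ccccc2)c1Br
F4 | step 5 | lithium 2-lithio-3,5-bis(benzyloxy)phenoxide | [Li]Oc1cc(OCc2ccccc2)cc(OCc2ccccc2)c1[Li]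
F5 | step 11 | 8-bromo-4β-(2,6-dimethylphenylthio)-3,5,7,3',4'-penta-O-benzylcatechin | c1ccccc1COc1cc(OCc3ccccc3)c2c(c1Br)O[C@H](c1ccc(OCc3ccccc3)c(OCc3ccccc3)c1)[C@@H](OCc1ccccc1)[C@H]2Sc1c(C)cccc1C
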